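**Retrosynthetic overview**

- Feature: ring A (C1–C6) carries three adjacent oxygens O3, O4 and O5 and the stilbene carbon on C1. O3 and O4 are tied through C7 (syringyl-bearing) and C8 (CH2OH-bearing) into the dioxane ring B. This pattern maps onto a 5-substituted 2-diazocyclohexane-1,3-dione: carbene carbon = C4, the two carbonyls = C3–O3 and C5–O5, ester carbon = C1.
- Late disconnections: global desilylation, then the stilbene C=C by Horner–Wadsworth–Emmons olefination of a ring A aldehyde (from the ester) with a 3,5-bis(silyloxy)benzyl phosphonate.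
- Ring A is aromatised late, by dehydrogenation of a tetrahydrobenzodioxinone through its silyl dienol ether.
- Key disconnection: C4–O4 and O3–C7 of ring B, formed in one operation from the diazo dione and the (2S,3S)-epoxide of bis-silylated sinapyl alcohol (metal carbenoid, oxonium ylide, formal [3+3]). C8 comes from a Sharpless epoxidation; C7 is re-formed with retention.
- Ring order: oxirane, then dioxene ring B on the preformed carbocycle, then aromatic ring A; the syringyl and resorcinol rings are bought.

Key step: step 7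

Assumption: ethyl 3,5-dioxocyclohexane-1-carboxylate is bought as such, and its ethyl ester is a spectator that is reduced later, so it replaces the free acid and saves an esterification. Lignan numbering is used throughout (ring A C1–C6, benzylic C7, C8 bearing the CH2O group).

**Route**

Step 1
Reactants: 1 sinapic acid
Product: 2 methyl sinapate
Conditions: MeOH, H2SO4 (cat.), reflux
Reagents that add atoms: methanol, CO
Why: Fischer esterification in excess methanol under acid catalysis converts only the carboxylic acid and leaves the phenol and the E-alkene untouched.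

Step 2
Reactants: 2 methyl sinapate
Product: 3 methyl (E)-3-[4-(tert-butyldimethylsilyloxy)-3,5-dimethoxyphenyl]prop-2-enoate
Conditions: TBSCl, imidazole, DMF, rt
Reagents that add atoms: tert-butyldimethylsilyl chloride, CC(C)(C)[Si](C)(C)Cl
Why: Imidazole-promoted silylation of the only hydroxyl group gives the aryl silyl ether, which keeps the phenol from quenching i-Bu2AlH, from binding titanium in step 4 and from O–H insertion in step 7.

Step 3
Reactants: 3 methyl (E)-3-[4-(tert-butyldimethylsilyloxy)-3,5-dimethoxyphenyl]prop-2-enoate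
Product: 4 (E)-3-[4-(tert-butyldimethylsilyloxy)-3,5-dimethoxyphenyl]prop-2-en-1-ol
Conditions: i-Bu2AlH (2.5 equiv), CH2Cl2, −78 °C; aqueous potassium sodium tartrate work-up
Reagents that add atoms: none
Why: 1,2-Reduction of the α,β-unsaturated ester by i-Bu2AlH at low temperature gives the E-allylic alcohol without conjugate reduction, and the aryl silyl ether is inert to the hydride.

Step 4
Reactants: 4 (E)-3-[4-(tert-butyldimethylsilyloxy)-3,5-dimethoxyphenyl]prop-2-en-1-ol
Product: 5 [(2S,3S)-3-[4-(tert-butyldimethylsilyloxy)-3,5-dimethoxyphenyl]oxiran-2-yl]methanol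
Conditions: Ti(OiPr)4 (10 mol%), L-(+)-diisopropyl tartrate (12 mol%), t-BuOOH (decane), 4 Å molecular sieves, CH2Cl2, −20 °C
Reagents that add atoms: tert-butyl hydroperoxide, CC(C)(C)OO
Why: Sharpless asymmetric epoxidation, in which the titanium–L-(+)-tartrate complex delivers the peroxide oxygen to the face of the E-allylic alcohol that gives the (2S,3S)-epoxy alcohol, sets C8 of the target and C7 of the epoxide, while the catalytic loading with sieves at −20 °C limits Lewis-acid opening of the benzylic epoxide.

Step 5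
Reactants: 5 [(2S,3S)-3-[4-(tert-butyldimethylsilyloxy)-3,5-dimethoxyphenyl]oxiran-2-yl]methanol
Product: 6 (2S,3S)-2-[(tert-butyldimethylsilyloxy)methyl]-3-[4-(tert-butyldimethylsilyloxy)-3,5-dimethoxyphenyl]oxirane
Conditions: TBSCl, imidazole, CH2Cl2, 0 °C → rt
Reagents that add atoms: tert-butyldimethylsilyl chloride, CC(C)(C)[Si](C)(C)Cl
Why: Silylation of the primary alcohol under mildly basic conditions leaves the epoxide intact and removes the only O–H bond that would otherwise intercept the carbenoid in step 7.

Step 6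
Reactants: 7 ethyl 3,5-dioxocyclohexane-1-carboxylate
Product: 8 ethyl 4-diazo-3,5-dioxocyclohexane-1-carboxylate
Conditions: 4-acetamidobenzenesulfonyl azide, Et3N, MeCN, 0 °C → rt
Reagents that add atoms: 4-acetamidobenzenesulfonyl azide, CC(=O)Nc1ccc(cc1)S(=O)(=O)N=[N+]=[N-]
Why: Regitz diazo transfer from the sulfonyl azide to the doubly activated methylene between the two ketones is fast under triethylamine, and the remote ester takes no part.

Step 7
Reactants: 6 (2S,3S)-2-[(tert-butyldimethylsilyloxy)methyl]-3-[4-(tert-butyldimethylsilyloxy)-3,5-dimethoxyphenyl]oxirane; 8 ethyl 4-diazo-3,5-dioxocyclohexane-1-carboxylate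
Product: 10 ethyl (2S,3S)-2-[4-(tert-butyldimethylsilyloxy)-3,5-dimethoxyphenyl]-3-[(tert-butyldimethylsilyloxy)methyl]-5-oxo-2,3,5,6,7,8-hexahydro-1,4-benzodioxine-7-carboxylate as a mixture of epimers at the ester carbon, via oxiranium ylide 9 (not isolated)
Conditions: [CpRu(CH3CN)3]PF6 (5 mol%), 1,10-phenanthroline (5 mol%), CH2Cl2, 60 °C (sealed tube), 8 (2 equiv) added slowly
Reagents that add atoms: none
Why: The ruthenium complex decomposes 8 to an electrophilic metal carbene whose carbon (C4) is attacked by the epoxide oxygen of 6, giving oxiranium ylide 9 and the C4–O4 bond; the strained C7–O bond of 9 then ionises in an SN1-like way, helped by the electron-rich aryl group, and the enolate oxygen, held syn by the six-membered ring, collapses on C7 to form the O3–C7 bond. The closest known reaction type is the metal-carbenoid condensation of α-diazo-β-dicarbonyl compounds with epoxides to 1,4-dioxenes, applied here to a cyclic diazo dione and a trans-disubstituted aryl epoxide. Ring B is closed by this front-side ring expansion of the three-membered oxiranium ring, a formal [3+3] union of the O–C–C unit of the epoxide with the C–C–O unit of the keto carbene. C8 keeps its configuration because its C–O bond is never broken, and C7 is re-formed with retention, controlled by collapse of the tight ion pair on the face of the departing oxygen and by the preference for the diequatorial trans arrangement, so (2S,3S)-6 should give (7S,8S)-10. The step needs cleavage of the benzylic C7–O bond and not the C8–O bond, which the aryl group secures, and it needs ring closure to outrun loss of alkene from the ylide and carbene dimerisation, which the geometrically fixed enolate and the slow addition of 8 favour. The two carbonyls of 8 are equivalent, so no regiochemical question arises on the dione side, and the uncontrolled stereocentre at the ester carbon is erased in step 8.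

Step 8
Reactants: 10 ethyl (2S,3S)-2-[4-(tert-butyldimethylsilyloxy)-3,5-dimethoxyphenyl]-3-[(tert-butyldimethylsilyloxy)methyl]-5-oxo-2,3,5,6,7,8-hexahydro-1,4-benzodioxine-7-carboxylate
Product: 12 ethyl (2S,3S)-5-(tert-butyldimethylsilyloxy)-2-[4-(tert-butyldimethylsilyloxy)-3,5-dimethoxyphenyl]-3-[(tert-butyldimethylsilyloxy)methyl]-2,3-dihydro-1,4-benzodioxine-7-carboxylate, via silyl dienol ether 11 (not isolated)
Conditions: TBSOTf, Et3N, CH2Cl2, 0 °C; NaHCO3 wash; then DDQ, CH2Cl2, 0 °C → rt
Reagents that add atoms: tert-butyldimethylsilyl triflate, CC(C)(C)[Si](C)(C)OS(=O)(=O)C(F)(F)F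
Why: Soft enolisation with TBSOTf and triethylamine should give the cross-conjugated silyl dienol ether 11, and DDQ then dehydrogenates this electron-rich silyloxy cyclohexadiene (hydride abstraction followed by proton loss) to the arene, so that ring A is aromatised, the C5 phenol emerges already silylated and the epimeric ester carbon becomes planar, while C7 and C8 are not involved.

Step 9
Reactants: 12 ethyl (2S,3S)-5-(tert-butyldimethylsilyloxy)-2-[4-(tert-butyldimethylsilyloxy)-3,5-dimethoxyphenyl]-3-[(tert-butyldimethylsilyloxy)methyl]-2,3-dihydro-1,4-benzodioxine-7-carboxylate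
Product: 13 [(2S,3S)-5-(tert-butyldimethylsilyloxy)-2-[4-(tert-butyldimethylsilyloxy)-3,5-dimethoxyphenyl]-3-[(tert-butyldimethylsilyloxy)methyl]-2,3-dihydro-1,4-benzodioxin-7-yl]methanol
Conditions: i-Bu2AlH (2.5 equiv), CH2Cl2, −78 → 0 °C; aqueous potassium sodium tartrate work-up
Reagents that add atoms: none
Why: Reduction of the aryl ester by i-Bu2AlH to the benzylic alcohol tolerates the silyl ethers and the benzodioxane, and no stereocentre is touched.

Step 10
Reactants: 13 [(2S,3S)-5-(tert-butyldimethylsilyloxy)-2-[4-(tert-butyldimethylsilyloxy)-3,5-dimethoxyphenyl]-3-[(tert-butyldimethylsilyloxy)methyl]-2,3-dihydro-1,4-benzodioxin-7-yl]methanol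
Product: 14 (2S,3S)-5-(tert-butyldimethylsilyloxy)-2-[4-(tert-butyldimethylsilyloxy)-3,5-dimethoxyphenyl]-3-[(tert-butyldimethylsilyloxy)methyl]-2,3-dihydro-1,4-benzodioxine-7-carbaldehyde
Conditions: MnO2 (excess), CH2Cl2, rt
Reagents that add atoms: none
Why: MnO2 oxidises benzylic alcohols selectively to aldehydes without over-oxidation and without affecting silyl ethers or the electron-rich rings.

Step 11
Reactants: 15 3,5-dihydroxybenzyl alcohol
Product: 16 tert-butyl{[3,5-bis(tert-butyldimethylsilyloxy)phenyl]methoxy}dimethylsilane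
Conditions: TBSCl (3.3 equiv), imidazole, DMF, rt
Reagents that add atoms: tert-butyldimethylsilyl chloride, CC(C)(C)[Si](C)(C)Cl
Why: Exhaustive imidazole-promoted silylation caps both phenols and the benzylic alcohol, the latter serving as the precursor of the bromide.

Step 12
Reactants: 16 tert-butyl{[3,5-bis(tert-butyldimethylsilyloxy)phenyl]methoxy}dimethylsilane
Product: 17 3,5-bis(tert-butyldimethylsilyloxy)benzyl bromide
Conditions: Ph3PBr2, CH2Cl2, 0 °C → rt
Reagents that add atoms: triphenylphosphine dibromide, BrP(Br)(c1ccccc1)(c1ccccc1)c1ccccc1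
Why: Ph3PBr2 converts a primary benzylic silyl ether directly into the bromide through an alkoxyphosphonium bromide and SN2 displacement (Appel-type reaction), whereas the aryl silyl ethers cannot be displaced at sp2 carbon and stay in place.

Step 13
Reactants: 17 3,5-bis(tert-butyldimethylsilyloxy)benzyl bromide
Product: 18 diethyl [3,5-bis(tert-butyldimethylsilyloxy)benzyl]phosphonate
Conditions: P(OEt)3 (neat), 130 °C
Reagents that add atoms: triethyl phosphite, CCOP(OCC)OCC
Why: Michaelis–Arbuzov reaction of the benzylic bromide with triethyl phosphite gives the phosphonate with loss of bromoethane, and aryl silyl ethers withstand the neutral thermal conditions.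

Step 14
Reactants: 14 (2S,3S)-5-(tert-butyldimethylsilyloxy)-2-[4-(tert-butyldimethylsilyloxy)-3,5-dimethoxyphenyl]-3-[(tert-butyldimethylsilyloxy)methyl]-2,3-dihydro-1,4-benzodioxine-7-carbaldehyde; 18 diethyl [3,5-bis(tert-butyldimethylsilyloxy)benzyl]phosphonate
Product: 19 pentakis(tert-butyldimethylsilyl) ether of the target: the (7S,8S)-benzodioxane E-stilbene with all five hydroxyl groups silylated
Conditions: 18, NaN(SiMe3)2, THF, 0 °C; then 14, 0 °C → rt, protected from light
Reagents that add atoms: none
Why: Horner–Wadsworth–Emmons olefination of the aromatic aldehyde with the benzylic phosphonate anion gives the E-stilbene through reversible addition and syn-elimination of phosphate under thermodynamic control, and the non-nucleophilic amide base spares the aryl silyl ethers and the stereocentres.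

Step 15
Reactants: 19 pentakis(tert-butyldimethylsilyl) ether of the target
Product: 20 CNP0319597.1, 5-[(E)-2-[(2S,3S)-8-hydroxy-3-(4-hydroxy-3,5-dimethoxyphenyl)-2-(hydroxymethyl)-2,3-dihydro-1,4-benzodioxin-6-yl]ethenyl]benzene-1,3-diol
Conditions: Bu4NF, AcOH (1:1, excess), THF, 0 °C → rt, protected from light
Reagents that add atoms: none
Why: Fluoride cleaves all five Si–O bonds owing to the strength of the Si–F bond, and buffering with acetic acid keeps the liberated phenols protonated so that the 4-hydroxyaryl benzylic ether at C7 should not open through a quinone methide and the (7S,8S) configuration and the E-alkene are retained.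

**Compound list**

1 | sinapic acid | COc1cc(/C=C/C(=O)O)cc(OC)c1O | starting material
2 | methyl sinapate | COC(=O)/C=C/c1cc(OC)c(O)c(OC)c1 | intermediate
3 | methyl (E)-3-[4-(tert-butyldimethylsilyloxy)-3,5-dimethoxyphenyl]prop-2-enoate | COC(=O)/C=C/c1cc(OC)c(O[Si](C)(C)C(C)(C)C)c(OC)c1 | intermediate
4 | (E)-3-[4-(tert-butyldimethylsilyloxy)-3,5-dimethoxyphenyl]prop-2-en-1-ol | OC/C=C/c1cc(OC)c(O[Si](C)(C)C(C)(C)C)c(OC)c1 | intermediate
5 | [(2S,3S)-3-[4-(tert-butyldimethylsilyloxy)-3,5-dimethoxyphenyl]oxiran-2-yl]methanol | COc1cc([C@@H]2O[C@H]2CO)cc(OC)c1O[Si](C)(C)C(C)(C)C | intermediate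
6 | (2S,3S)-2-[(tert-butyldimethylsilyloxy)methyl]-3-[4-(tert-butyldimethylsilyloxy)-3,5-dimethoxyphenyl]oxirane | COc1cc([C@@H]2O[C@H]2CO[Si](C)(C)C(C)(C)C)cc(OC)c1O[Si](C)(C)C(C)(C)C | intermediate
7 | ethyl 3,5-dioxocyclohexane-1-carboxylate | CCOC(=O)C1CC(=O)CC(=O)C1 | starting material
8 | ethyl 4-diazo-3,5-dioxocyclohexane-1-carboxylate | CCOC(=O)C1CC(=O)C(=[N+]=[N-])C(=O)C1 | intermediate
9 | oxiranium ylide: epoxide oxygen of 6 bonded to C4 of the dione enolate (zwitterion, drawn metal-free) | CCOC(=O)C1CC(=O)C([O+]2[C@@H](CO[Si](C)(C)C(C)(C)C)[C@@H]2c3cc(OC)c(O[Si](C)(C)C(C)(C)C)c(OC)c3)=C([O-])C1 | intermediate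
10 | ethyl (2S,3S)-2-[4-(tert-butyldimethylsilyloxy)-3,5-dimethoxyphenyl]-3-[(tert-butyldimethylsilyloxy)methyl]-5-oxo-2,3,5,6,7,8-hexahydro-1,4-benzodioxine-7-carboxylate (epimer mixture at the ester carbon) | COc1cc([C@@H]2OC3=C(O[C@H]2CO[Si](C)(C)C(C)(C)C)C(=O)CC(C(=O)OCC)C3)cc(OC)c1O[Si](C)(C)C(C)(C)C | intermediate
11 | silyl dienol ether of 10 (5-silyloxy-5,6-ene, cross-conjugated with the dioxene double bond) | COc1cc([C@@H]2OC3=C(O[C@H]2CO[Si](C)(C)C(C)(C)C)C(O[Si](C)(C)C(C)(C)C)=CC(C(=O)OCC)C3)cc(OC)c1O[Si](C)(C)C(C)(C)C | intermediate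
12 | ethyl (2S,3S)-5-(tert-butyldimethylsilyloxy)-2-[4-(tert-butyldimethylsilyloxy)-3,5-dimethoxyphenyl]-3-[(tert-butyldimethylsilyloxy)methyl]-2,3-dihydro-1,4-benzodioxine-7-carboxylate | COc1cc([C@@H]2Oc3cc(C(=O)OCC)cc(O[Si](C)(C)C(C)(C)C)c3O[C@H]2CO[Si](C)(C)C(C)(C)C)cc(OC)c1O[Si](C)(C)C(C)(C)C | intermediate
13 | [(2S,3S)-5-(tert-butyldimethylsilyloxy)-2-[4-(tert-butyldimethylsilyloxy)-3,5-dimethoxyphenyl]-3-[(tert-butyldimethylsilyloxy)methyl]-2,3-dihydro-1,4-benzodioxin-7-yl]methanol | COc1cc([C@@H]2Oc3cc(CO)cc(O[Si](C)(C)C(C)(C)C)c3O[C@H]2CO[Si](C)(C)C(C)(C)C)cc(OC)c1O[Si](C)(C)C(C)(C)C | intermediate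
14 | (2S,3S)-5-(tert-butyldimethylsilyloxy)-2-[4-(tert-butyldimethylsilyloxy)-3,5-dimethoxyphenyl]-3-[(tert-butyldimethylsilyloxy)methyl]-2,3-dihydro-1,4-benzodioxine-7-carbaldehyde | COc1cc([C@@H]2Oc3cc(C=O)cc(O[Si](C)(C)C(C)(C)C)c3O[C@H]2CO[Si](C)(C)C(C)(C)C)cc(OC)c1O[Si](C)(C)C(C)(C)C | intermediate
15 | 3,5-dihydroxybenzyl alcohol | OCc1cc(O)cc(O)c1 | starting material
16 | tert-butyl{[3,5-bis(tert-butyldimethylsilyloxy)phenyl]methoxy}dimethylsilane | CC(C)(C)[Si](C)(C)OCc1cc(O[Si](C)(C)C(C)(C)C)cc(O[Si](C)(C)C(C)(C)C)c1 | intermediate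
17 | 3,5-bis(tert-butyldimethylsilyloxy)benzyl bromide | BrCc1cc(O[Si](C)(C)C(C)(C)C)cc(O[Si](C)(C)C(C)(C)C)c1 | intermediate
18 | diethyl [3,5-bis(tert-butyldimethylsilyloxy)benzyl]phosphonate | CCOP(=O)(OCC)Cc1cc(O[Si](C)(C)C(C)(C)C)cc(O[Si](C)(C)C(C)(C)C)c1 | intermediate
19 | pentakis(tert-butyldimethylsilyl) ether of the target, (7S,8S), E-stilbene | COc1cc([C@@H]2Oc3cc(/C=C/c4cc(O[Si](C)(C)C(C)(C)C)cc(O[Si](C)(C)C(C)(C)C)c4)cc(O[Si](C)(C)C(C)(C)C)c3O[C@H]2CO[Si](C)(C)C(C)(C)C)cc(OC)c1O[Si](C)(C)C(C)(C)C | intermediate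
20 | CNP0319597.1, 5-[(E)-2-[(2S,3S)-8-hydroxy-3-(4-hydroxy-3,5-dimethoxyphenyl)-2-(hydroxymethyl)-2,3-dihydro-1,4-benzodioxin-6-yl]ethenyl]benzene-1,3-diol | COc1cc([C@@H]2Oc3cc(/C=C/c4cc(O)cc(O)c4)cc(O)c3O[C@H]2CO)cc(OC)c1O | target

**Step count**

Total step count: 15.
Longest linear sequence: 11 steps (steps 1–5, 7–10, 14 and 15, from sinapic acid).

**Steps most likely to fail**

Step 7. Three things may go wrong:
- the oxonium ylide may fragment with loss of the alkene (deoxygenation of the epoxide) in place of ring expansion;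
- the benzylic cation may live long enough to erode the trans selectivity at C7;
- the ruthenium catalyst may fail to decompose the cyclic diazo dione at a useful rate.

The fallback builds the same two bonds stepwise and sets out from 6. Acid-catalysed methanolysis (MeOH, pyridinium p-toluenesulfonate, 0 °C) opens the epoxide at the benzylic carbon and should give the C7 methyl ether C8 alcohol F1, whose C7 configuration is unimportant. Rh2(OAc)4-catalysed O–H insertion of the carbene from 8 into the C8 hydroxyl (CH2Cl2, reflux) then forms the C4–O4 bond without touching C8 and gives the 2-alkoxy-3-hydroxycyclohexenone F2. BF3·OEt2 (CH2Cl2, −40 °C) ionises the benzylic methyl ether, and the enol oxygen closes on C7 under thermodynamic control to the trans product, which rejoins the route at 10.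

Step 8. DDQ may abstract hydride at the benzylic C7–H of the electron-rich aryl ether. The silyl dienol ether may also hydrolyse back to the enone, or the activated vinylogous ester may open at C7 under TBSOTf. The fallback is a selenoxide dehydrogenation from 10. LiN(i-Pr)2 (THF, −78 °C) then PhSeCl should give the α-phenylselanyl ketone F3. H2O2 with pyridine (CH2Cl2, 0 °C) brings about selenoxide syn-elimination and tautomerisation in the same flask, giving the ring A phenol F4. TBSCl and imidazole in DMF then return to the route at 12.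

Step 4. Lewis-acid opening of the benzylic epoxide by titanium alkoxide, tartrate or isopropanol during the reaction or work-up may destroy the product, and the enantioselectivity may be eroded. The fallback avoids Lewis acids and sets out from 4. Silylation (TBSCl, imidazole, CH2Cl2) gives the bis-silyl ether of sinapyl alcohol F5. Shi epoxidation follows, with the L-fructose-derived enantiomer of the Shi ketone (KHSO5 used as 2KHSO5·KHSO4·K2SO4, K2CO3 buffer, MeCN/dimethoxymethane/water, 0 °C). The D-fructose-derived ketone gives (R,R)-epoxides from trans-alkenes, so its enantiomer should give the (2S,3S)-epoxide directly, rejoining the route at 6.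

**Further compounds**

F1 | step 7 | (2S)-3-(tert-butyldimethylsilyloxy)-1-[4-(tert-butyldimethylsilyloxy)-3,5-dimethoxyphenyl]-1-methoxypropan-2-ol (C7 methyl ether, either C7 epimer) | COc1cc(C(OC)[C@@H](O)CO[Si](C)(C)C(C)(C)C)cc(OC)c1O[Si](C)(C)C(C)(C)C
F2 | step 7 | ethyl 4-{[(2S)-3-(tert-butyldimethylsilyloxy)-1-[4-(tert-butyldimethylsilyloxy)-3,5-dimethoxyphenyl]-1-methoxypropan-2-yl]oxy}-3-hydroxy-5-oxocyclohex-3-ene-1-carboxylate | CCOC(=O)C1CC(=O)C(O[C@@H](CO[Si](C)(C)C(C)(C)C)C(OC)c2cc(OC)c(O[Si](C)(C)C(C)(C)C)c(OC)c2)=C(O)C1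
F3 | step 8 | 6-phenylselanyl derivative of 10 (selenium on the CH2 between the ketone and the ester carbon) | COc1cc([C@@H]2OC3=C(O[C@H]2CO[Si](C)(C)C(C)(C)C)C(=O)C([Se]c4ccccc4)C(C(=O)OCC)C3)cc(OC)c1O[Si](C)(C)C(C)(C)C
F4 | step 8 | ethyl (2S,3S)-2-[4-(tert-butyldimethylsilyloxy)-3,5-dimethoxyphenyl]-3-[(tert-butyldimethylsilyloxy)methyl]-5-hydroxy-2,3-dihydro-1,4-benzodioxine-7-carboxylate | COc1cc([C@@H]2Oc3cc(C(=O)OCC)cc(O)c3O[C@H]2CO[Si](C)(C)C(C)(C)C)cc(OC)c1O[Si](C)(C)C(C)(C)C
F5 | step 4 | tert-butyl{[(E)-3-[4-(tert-butyldimethylsilyloxy)-3,5-dimethoxyphenyl]prop-2-en-1-yl]oxy}dimethylsilane | CC(C)(C)[Si](C)(C)OC/C=C/c1cc(OC)c(O[Si](C)(C)C(C)(C)C)c(OC)c1
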